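**Retrosynthetic overview**

1. Numbering: C1 ketone, C2=C3, C4–OAc, C5–OH (quaternary), C6–OAc, C7–C20 alkyl; the target is (4R,5S,6S). The plan rests on the unbranched run C2–C7: its oxygens at C4, C5 and C6 repeat C4, C3 and C2 of D-allose, C1 is a one-carbon branch on C5, and the only ring is the cyclopentenone C1–C5.
2. The C2=C3 enone is traced back to the saturated ketone (Saegusa–Ito). The ring is then cut at C1–C2 to an open-chain 4-pentenal (rhodium hydroacylation of the formyl C1–H across the C2=C3 vinyl group).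
3. The pentenal maps onto diacetone glucose: C1 comes from 1,3-dithiane added to the 3-ulose on the convex face (sets C5, allo); C2=C3 comes from the sugar 5,6-diol; C8–C20 come from a tridecyl cuprate that opens the sugar C1–C2 epoxide (C7 = sugar C1).
4. Ring order: one ring only, closed in step 14 after C4, C5 and C6 are all in place.

Key step: step 14

Remark: an oxygen on the carbon next to the acyl group cannot chelate rhodium (a four-membered ring would be needed), so the C5 hydroxyl is carried through the ring closure as a triethylsilyl ether. Sugar O3 and O4 are tied as an acetonide while the chain is attached, so that neither epoxide migration nor tetrahydrofuran closure can compete.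

**Route**

Step 1
Reactants: 1 1,2:5,6-di-O-isopropylidene-α-D-glucofuranose
Product: 2 1,2:5,6-di-O-isopropylidene-α-D-ribo-hexofuranos-3-ulose
Conditions: DMSO, Ac2O, rt; product dried azeotropically (toluene)
Reagents that add atoms: none
Why: Albright–Goldman oxidation of the only free hydroxyl should give the 3-ulose with both acetonides intact; no stereocentre is formed.

Step 2
Reactants: 2 1,2:5,6-di-O-isopropylidene-α-D-ribo-hexofuranos-3-ulose; 3 1,3-dithiane
Product: 5 3-C-(1,3-dithian-2-yl)-1,2:5,6-di-O-isopropylidene-α-D-allofuranose, via 2-lithio-1,3-dithiane 4 (not isolated)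
Conditions: 3, n-BuLi, THF, −30 °C; then 2, −78 to −20 °C; aq. NH4Cl
Reagents that add atoms: none
Why: Corey–Seebach addition of the formyl anion equivalent should occur on the convex β face of the cis-fused furanose–dioxolane bicycle, anti to the 1,2-acetonide, so the new C–C bond is β and the tertiary hydroxyl α (allo), which is C5 of the target.

Step 3
Reactants: 5 3-C-(1,3-dithian-2-yl)-1,2:5,6-di-O-isopropylidene-α-D-allofuranose
Product: 6 3-C-(1,3-dithian-2-yl)-1,2-O-isopropylidene-α-D-allofuranose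
Conditions: AcOH/H2O (7:3), 40 °C
Reagents that add atoms: none
Why: Chemoselective acetal hydrolysis, the terminal dioxolane being cleaved much faster than the anomeric acetonide fused to the furanose; the dithiane is inert to aqueous acid.

Step 4
Reactants: 6 3-C-(1,3-dithian-2-yl)-1,2-O-isopropylidene-α-D-allofuranose
Product: 8 5,6-dideoxy-3-C-(1,3-dithian-2-yl)-1,2-O-isopropylidene-α-D-ribo-hex-5-enofuranose, via cyclic 5,6-thionocarbonate 7 (not isolated)
Conditions: 1,1'-thiocarbonyldiimidazole, toluene, 80 °C; evaporate; P(OMe)3, 110 °C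
Reagents that add atoms: none
Why: Corey–Winter olefination turns the 5,6-diol into the terminal alkene through the five-membered thionocarbonate and loss of CO2; no C6 electrophile arises that the dithiane sulfur could alkylate, and the hindered tertiary hydroxyl should not react.

Step 5
Reactants: 8 5,6-dideoxy-3-C-(1,3-dithian-2-yl)-1,2-O-isopropylidene-α-D-ribo-hex-5-enofuranose
Product: 10 5,6-dideoxy-3-C-(1,3-dithian-2-yl)-D-ribo-hex-5-enitol, via lactol 9 (not isolated)
Conditions: TFA/H2O (9:1), 0 °C; evaporate; NaBH4, EtOH, 0 °C to rt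
Reagents that add atoms: none
Why: Acid hydrolysis of the anomeric acetonide followed by borohydride reduction of the lactol (through its open-chain aldehyde) gives the alditol; sugar C2, C3 and C4 are not touched.

Step 6
Reactants: 10 5,6-dideoxy-3-C-(1,3-dithian-2-yl)-D-ribo-hex-5-enitol
Product: 11 5,6-dideoxy-3-C-(1,3-dithian-2-yl)-1,2:3,4-di-O-isopropylidene-D-ribo-hex-5-enitol
Conditions: 2,2-dimethoxypropane, CSA (cat.), acetone, rt
Reagents that add atoms: 2,2-dimethoxypropane COC(C)(C)OC
Why: Acid-catalysed transketalisation should place a dioxolane on each vicinal diol pair (1,2 and 3,4), five-membered isopropylidene rings being preferred over dioxanes.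

Step 7
Reactants: 11 5,6-dideoxy-3-C-(1,3-dithian-2-yl)-1,2:3,4-di-O-isopropylidene-D-ribo-hex-5-enitol
Product: 12 5,6-dideoxy-3-C-(1,3-dithian-2-yl)-3,4-O-isopropylidene-D-ribo-hex-5-enitol
Conditions: AcOH/H2O (4:1), rt, stopped at full conversion of 11
Reagents that add atoms: none
Why: Selective acetal hydrolysis as in step 3: the unhindered terminal dioxolane should open well before the fully substituted 3,4-dioxolane, which is shielded by the dithiane, leaving O3 and O4 blocked.

Step 8
Reactants: 12 5,6-dideoxy-3-C-(1,3-dithian-2-yl)-3,4-O-isopropylidene-D-ribo-hex-5-enitol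
Product: 14 1,2-anhydro-5,6-dideoxy-3-C-(1,3-dithian-2-yl)-3,4-O-isopropylidene-D-ribo-hex-5-enitol, via primary tosylate 13 (not isolated)
Conditions: NaH (2.2 equiv), N-tosylimidazole (1.05 equiv), THF, 0 °C to rt
Reagents that add atoms: none
Why: One-pot sulfonylation and Williamson closure: the primary alkoxide is tosylated and the neighbouring C2 alkoxide displaces the tosylate at once (3-exo-tet), so C2 keeps its configuration and the tosylate has no lifetime in which the dithiane sulfur could attack it.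

Step 9
Reactants: 14 1,2-anhydro-5,6-dideoxy-3-C-(1,3-dithian-2-yl)-3,4-O-isopropylidene-D-ribo-hex-5-enitol; 15 1-bromotridecane
Product: 17 (1S)-1-[(4S,5R)-4-(1,3-dithian-2-yl)-2,2-dimethyl-5-vinyl-1,3-dioxolan-4-yl]pentadecan-1-ol, via tridecylmagnesium bromide 16 (not isolated)
Conditions: 15, Mg, THF; CuI (copper iodide, 10 mol%), then 14, THF, −40 to −10 °C; aq. NH4Cl
Reagents that add atoms: none
Why: Copper-catalysed Grignard opening of a terminal epoxide proceeds by SN2 attack at the unsubstituted carbon, which attaches C8–C20 to C7 and leaves the C6 carbinol configuration unchanged.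

Step 10
Reactants: 17 (1S)-1-[(4S,5R)-4-(1,3-dithian-2-yl)-2,2-dimethyl-5-vinyl-1,3-dioxolan-4-yl]pentadecan-1-ol
Product: 18 (3R,4S,5S)-4-(1,3-dithian-2-yl)nonadec-1-ene-3,4,5-triol
Conditions: TFA/H2O (4:1), CH2Cl2, 0 °C to rt
Reagents that add atoms: none
Why: Acid hydrolysis of the remaining dioxolane frees the C4 and C5 oxygens; the dithiane and the vinyl group tolerate aqueous acid, and ionisation at the tertiary carbinol is disfavoured by its two oxygenated neighbours.

Step 11
Reactants: 18 (3R,4S,5S)-4-(1,3-dithian-2-yl)nonadec-1-ene-3,4,5-triol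
Product: 19 (3R,4S,5S)-4-(1,3-dithian-2-yl)-4-hydroxynonadec-1-ene-3,5-diyl diacetate
Conditions: Ac2O, pyridine, DMAP (cat.), CH2Cl2, 0 °C to rt
Reagents that add atoms: acetic anhydride CC(=O)OC(C)=O
Why: Nucleophile-catalysed acylation should esterify the two secondary hydroxyls (C4 and C6), while the tertiary hydroxyl flanked by three branched carbons is too hindered to react.

Step 12
Reactants: 19 (3R,4S,5S)-4-(1,3-dithian-2-yl)-4-hydroxynonadec-1-ene-3,5-diyl diacetate
Product: 20 (2S,3R)-3-acetoxy-2-[(1S)-1-acetoxypentadecyl]-2-hydroxypent-4-enal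
Conditions: PhI(OCOCF3)2, MeCN/H2O (9:1), 0 °C, short reaction time
Reagents that add atoms: water O
Why: Oxidative thioacetal hydrolysis with a hypervalent iodine reagent: sulfur is oxidised, the thionium ion is trapped by water and the aldehyde is released within minutes under conditions that spare esters and an isolated vinyl group.

Step 13
Reactants: 20 (2S,3R)-3-acetoxy-2-[(1S)-1-acetoxypentadecyl]-2-hydroxypent-4-enal
Product: 21 (2S,3R)-3-acetoxy-2-[(1S)-1-acetoxypentadecyl]-2-(triethylsilyloxy)pent-4-enal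
Conditions: TESOTf, 2,6-lutidine, CH2Cl2, −78 to −20 °C
Reagents that add atoms: triethylsilyl triflate CC[Si](CC)(CC)OS(=O)(=O)C(F)(F)F
Why: Silyl triflate silylation of the tertiary hydroxyl, which now has the small formyl group as a neighbour; the aldehyde has no α-hydrogen and cannot enolise, and capping removes ketol-shift and hemiacetal pathways before the metal step.

Step 14
Reactants: 21 (2S,3R)-3-acetoxy-2-[(1S)-1-acetoxypentadecyl]-2-(triethylsilyloxy)pent-4-enal
Product: 22 (1S)-1-[(1S,2R)-2-acetoxy-5-oxo-1-(triethylsilyloxy)cyclopentyl]pentadecyl acetate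
Conditions: [Rh(dppe)(acetone)2]BF4 (10 mol%, from [Rh(nbd)(dppe)]BF4 and H2), degassed acetone, 25 °C
Reagents that add atoms: none
Why: The cationic monovalent rhodium centre inserts into the formyl C–H bond of 21 to give an acyl hydride of trivalent rhodium, the C2=C3 vinyl group binds, hydride is delivered to C3 so that rhodium ends on the terminal C2 in a six-membered acyl–alkyl rhodacycle, and C–C reductive elimination forms C1–C2 and returns the catalyst. This is the known cationic rhodium–diphosphine intramolecular hydroacylation of 4-pentenals to cyclopentanones, which tolerates oxygen substituents at the 2 and 3 positions of the pentenal. The one ring (C1–C5) closes in a formally 5-endo-trig sense with respect to the alkene, which is feasible because the bond is made by reductive elimination from the rhodacycle and not by direct attack. No stereocentre is created (C2 and C3 become CH2, C1 is trigonal), and C4, C5 and C6 are only carried through, C5 bearing no hydrogen. The step needs ring closure to outrun decarbonylation and needs hydride delivery to the internal carbon: the cis-chelating dppe leaves only the two sites required and turns over at room temperature, the fully substituted C5 folds the chain and slows the alkyl migration that precedes CO loss, and the unsubstituted vinyl terminus directs rhodium to C2. The reversible Markovnikov adduct is a five-membered rhodacycle in which the C4–H and C4–OAc bonds cannot become coplanar with Rh–C3, so it should neither isomerise the alkene nor expel acetate.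

Step 15
Reactants: 22 (1S)-1-[(1S,2R)-2-acetoxy-5-oxo-1-(triethylsilyloxy)cyclopentyl]pentadecyl acetate
Product: 24 (1S)-1-[(1S,5R)-5-acetoxy-2-oxo-1-(triethylsilyloxy)cyclopent-3-en-1-yl]pentadecyl acetate, via trimethylsilyl enol ether 23 (not isolated)
Conditions: TMSOTf, Et3N, CH2Cl2, 0 °C; aq. NaHCO3, concentrate; Pd(OAc)2 (1.1 equiv), MeCN, rt
Reagents that add atoms: none
Why: Soft enolisation can go only toward C2 because C5 is quaternary, and Saegusa–Ito oxidation (palladation of the enol silane, β-hydride elimination from C3) should give the C2=C3 enone without touching C4, C5 or C6.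

Step 16
Reactants: 24 (1S)-1-[(1S,5R)-5-acetoxy-2-oxo-1-(triethylsilyloxy)cyclopent-3-en-1-yl]pentadecyl acetate
Product: 25 (1S)-1-[(1S,5R)-5-acetoxy-1-hydroxy-2-oxocyclopent-3-en-1-yl]pentadecyl acetate
Conditions: HF·pyridine, THF/pyridine, 0 °C to rt
Reagents that add atoms: none
Why: Fluoride cleavage of the silyl ether under mildly acidic conditions should release the C5 hydroxyl without acetate migration or hydrolysis and without base that could degrade the 4-acetoxy enone.

**Compound list**

1 | 1,2:5,6-di-O-isopropylidene-α-D-glucofuranose | O[C@@H]1[C@H]2OC(C)(C)O[C@H]2O[C@@H]1[C@H]3COC(C)(C)O3 | starting material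
2 | 1,2:5,6-di-O-isopropylidene-α-D-ribo-hexofuranos-3-ulose | O=C1[C@H]2OC(C)(C)O[C@H]2O[C@@H]1[C@H]3COC(C)(C)O3 | intermediate
3 | 1,3-dithiane | C1CSCSC1 | starting material
4 | 2-lithio-1,3-dithiane | [Li]C1SCCCS1 | intermediate
5 | 3-C-(1,3-dithian-2-yl)-1,2:5,6-di-O-isopropylidene-α-D-allofuranose (3-OH on the α face, dithianyl on the β face) | O[C@@]1(C2SCCCS2)[C@H]3OC(C)(C)O[C@H]3O[C@@H]1[C@H]4COC(C)(C)O4 | intermediate
6 | 3-C-(1,3-dithian-2-yl)-1,2-O-isopropylidene-α-D-allofuranose | O[C@@]1(C2SCCCS2)[C@H]3OC(C)(C)O[C@H]3O[C@@H]1[C@H](O)CO | intermediate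
7 | 3-C-(1,3-dithian-2-yl)-1,2-O-isopropylidene-5,6-O-thiocarbonyl-α-D-allofuranose | O[C@@]1(C2SCCCS2)[C@H]3OC(C)(C)O[C@H]3O[C@@H]1[C@H]4COC(=S)O4 | intermediate
8 | 5,6-dideoxy-3-C-(1,3-dithian-2-yl)-1,2-O-isopropylidene-α-D-ribo-hex-5-enofuranose | O[C@@]1(C2SCCCS2)[C@H]3OC(C)(C)O[C@H]3O[C@@H]1C=C | intermediate
9 | 5,6-dideoxy-3-C-(1,3-dithian-2-yl)-D-ribo-hex-5-enofuranose (lactol, both anomers) | O[C@@]1(C2SCCCS2)[C@@H](O)C(O)O[C@@H]1C=C | intermediate
10 | 5,6-dideoxy-3-C-(1,3-dithian-2-yl)-D-ribo-hex-5-enitol, i.e. (2S,3R,4R)-3-(1,3-dithian-2-yl)hex-5-ene-1,2,3,4-tetrol | OC[C@H](O)[C@@](O)(C1SCCCS1)[C@H](O)C=C | intermediate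
11 | 5,6-dideoxy-3-C-(1,3-dithian-2-yl)-1,2:3,4-di-O-isopropylidene-D-ribo-hex-5-enitol | C=C[C@H]1OC(C)(C)O[C@@]1(C2SCCCS2)[C@@H]3COC(C)(C)O3 | intermediate
12 | 5,6-dideoxy-3-C-(1,3-dithian-2-yl)-3,4-O-isopropylidene-D-ribo-hex-5-enitol | C=C[C@H]1OC(C)(C)O[C@@]1(C2SCCCS2)[C@@H](O)CO | intermediate
13 | 5,6-dideoxy-3-C-(1,3-dithian-2-yl)-3,4-O-isopropylidene-1-O-(p-toluenesulfonyl)-D-ribo-hex-5-enitol | C=C[C@H]1OC(C)(C)O[C@@]1(C2SCCCS2)[C@@H](O)COS(=O)(=O)c3ccc(C)cc3 | intermediate
14 | 1,2-anhydro-5,6-dideoxy-3-C-(1,3-dithian-2-yl)-3,4-O-isopropylidene-D-ribo-hex-5-enitol | C=C[C@H]1OC(C)(C)O[C@@]1(C2SCCCS2)[C@@H]3CO3 | intermediate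
15 | 1-bromotridecane | CCCCCCCCCCCCCBr | starting material
16 | tridecylmagnesium bromide | CCCCCCCCCCCCC[Mg]Br | intermediate
17 | (1S)-1-[(4S,5R)-4-(1,3-dithian-2-yl)-2,2-dimethyl-5-vinyl-1,3-dioxolan-4-yl]pentadecan-1-ol | CCCCCCCCCCCCCC[C@H](O)[C@]1(C2SCCCS2)OC(C)(C)O[C@@H]1C=C | intermediate
18 | (3R,4S,5S)-4-(1,3-dithian-2-yl)nonadec-1-ene-3,4,5-triol | CCCCCCCCCCCCCC[C@H](O)[C@@](O)(C1SCCCS1)[C@H](O)C=C | intermediate
19 | (3R,4S,5S)-4-(1,3-dithian-2-yl)-4-hydroxynonadec-1-ene-3,5-diyl diacetate | CCCCCCCCCCCCCC[C@H](OC(C)=O)[C@@](O)(C1SCCCS1)[C@H](OC(C)=O)C=C | intermediate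
20 | (2S,3R)-3-acetoxy-2-[(1S)-1-acetoxypentadecyl]-2-hydroxypent-4-enal | CCCCCCCCCCCCCC[C@H](OC(C)=O)[C@@](O)(C=O)[C@H](OC(C)=O)C=C | intermediate
21 | (2S,3R)-3-acetoxy-2-[(1S)-1-acetoxypentadecyl]-2-(triethylsilyloxy)pent-4-enal | CCCCCCCCCCCCCC[C@H](OC(C)=O)[C@@](O[Si](CC)(CC)CC)(C=O)[C@H](OC(C)=O)C=C | intermediate
22 | (1S)-1-[(1S,2R)-2-acetoxy-5-oxo-1-(triethylsilyloxy)cyclopentyl]pentadecyl acetate | CCCCCCCCCCCCCC[C@H](OC(C)=O)[C@@]1(O[Si](CC)(CC)CC)C(=O)CC[C@H]1OC(C)=O | intermediate
23 | (1S)-1-[(1S,5R)-5-acetoxy-1-(triethylsilyloxy)-2-(trimethylsilyloxy)cyclopent-2-en-1-yl]pentadecyl acetate | CCCCCCCCCCCCCC[C@H](OC(C)=O)[C@@]1(O[Si](CC)(CC)CC)C(O[Si](C)(C)C)=CC[C@H]1OC(C)=O | intermediate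
24 | (1S)-1-[(1S,5R)-5-acetoxy-2-oxo-1-(triethylsilyloxy)cyclopent-3-en-1-yl]pentadecyl acetate | CCCCCCCCCCCCCC[C@H](OC(C)=O)[C@@]1(O[Si](CC)(CC)CC)C(=O)C=C[C@H]1OC(C)=O | intermediate
25 | (1S)-1-[(1S,5R)-5-acetoxy-1-hydroxy-2-oxocyclopent-3-en-1-yl]pentadecyl acetate | CCCCCCCCCCCCCC[C@H](OC(C)=O)[C@@]1(O)C(=O)C=C[C@H]1OC(C)=O | target

**Step count**

Total: 16 steps. Longest linear sequence: 16 steps (1 to 25); 3 and 15 enter in steps 2 and 9.

**Steps most likely to fail**

Step 14 (ring closure). The acyl hydride may lose CO and leave a rhodium carbonyl that no longer turns over, or the congested neopentyl-type aldehyde may enter the cycle too slowly. The fallback sets out from 21 and builds the ring by metathesis. Chemoselective Nozaki–Hiyama–Kishi vinylation of the aldehyde (vinyl bromide, CrCl2, NiCl2 cat., DMF) would give the divinyl carbinol (3R)-3-acetoxy-2-[(1S)-1-acetoxypentadecyl]-1-hydroxy-2-(triethylsilyloxy)... as (1S)-1-[(3R,4S)-3-acetoxy-5-hydroxy-4-(triethylsilyloxy)hepta-1,6-dien-4-yl]pentadecyl acetate F1, a mixture at the new carbinol carbon. Ring-closing metathesis with the second-generation Grubbs catalyst (CH2Cl2, 40 °C) would join the two vinyl groups to the cyclopentenol (1S)-1-[(1S,5R)-5-acetoxy-2-hydroxy-1-(triethylsilyloxy)cyclopent-3-en-1-yl]pentadecyl acetate F2. Dess–Martin oxidation of this allylic alcohol removes the extra stereocentre and returns to the route at 24, so steps 14 and 15 are bypassed.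

Step 15 (enone formation). Zerovalent palladium released in the oxidation may ionise the allylic acetate that the oxidation itself creates at C4, or protodesilylation may return 22. The fallback sets out from 22 and uses selenium. The enol silane 23 is made as before and treated with PhSeCl (CH2Cl2, −78 °C) to give the 2-phenylselanyl ketone (1S)-1-[(1S,2R)-2-acetoxy-5-oxo-4-(phenylselanyl)-1-(triethylsilyloxy)cyclopentyl]pentadecyl acetate F3. H2O2 and pyridine (CH2Cl2, 0 °C) would oxidise it to the selenoxide (1S)-1-[(1S,2R)-2-acetoxy-5-oxo-4-(phenylseleninyl)-1-(triethylsilyloxy)cyclopentyl]pentadecyl acetate F4, which undergoes syn-elimination toward C3 and returns to the route at 24.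

Step 12 (aldehyde unmasking). Oxidative hydrolysis at the hindered thioacetal carbon may be slow, the iodane may attack the vinyl group, and the free α-hydroxy aldehyde may be lost on isolation. The fallback sets out from 19 and exchanges the thioacetal instead of hydrolysing it. PhI(OCOCF3)2 in dry methanol would give the dimethyl acetal (3R,4S,5S)-4-(dimethoxymethyl)-4-hydroxynonadec-1-ene-3,5-diyl diacetate F5. Excess TESOTf with 2,6-lutidine (CH2Cl2, 0 °C) would silylate the tertiary hydroxyl and convert the acetal into the N-(1-methoxyalkyl)-2,6-lutidinium triflate F6, which water hydrolyses on work-up. This returns to the route at 21, so 20 and step 13 are bypassed.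

**Further compounds**

F1 | step 14 | (1S)-1-[(3R,4S)-3-acetoxy-5-hydroxy-4-(triethylsilyloxy)hepta-1,6-dien-4-yl]pentadecyl acetate (mixture at C5 of the heptadiene) | CCCCCCCCCCCCCC[C@H](OC(C)=O)[C@@](O[Si](CC)(CC)CC)(C(O)C=C)[C@H](OC(C)=O)C=C
F2 | step 14 | (1S)-1-[(1S,5R)-5-acetoxy-2-hydroxy-1-(triethylsilyloxy)cyclopent-3-en-1-yl]pentadecyl acetate (mixture at the carbinol carbon) | CCCCCCCCCCCCCC[C@H](OC(C)=O)[C@@]1(O[Si](CC)(CC)CC)C(O)C=C[C@H]1OC(C)=O
F3 | step 15 | (1S)-1-[(1S,2R)-2-acetoxy-5-oxo-4-(phenylselanyl)-1-(triethylsilyloxy)cyclopentyl]pentadecyl acetate | CCCCCCCCCCCCCC[C@H](OC(C)=O)[C@@]1(O[Si](CC)(CC)CC)C(=O)C([Se]c2ccccc2)C[C@H]1OC(C)=O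
F4 | step 15 | (1S)-1-[(1S,2R)-2-acetoxy-5-oxo-4-(phenylseleninyl)-1-(triethylsilyloxy)cyclopentyl]pentadecyl acetate | CCCCCCCCCCCCCC[C@H](OC(C)=O)[C@@]1(O[Si](CC)(CC)CC)C(=O)C([Se](=O)c2ccccc2)C[C@H]1OC(C)=O
F5 | step 12 | (3R,4S,5S)-4-(dimethoxymethyl)-4-hydroxynonadec-1-ene-3,5-diyl diacetate | CCCCCCCCCCCCCC[C@H](OC(C)=O)[C@@](O)(C(OC)OC)[C@H](OC(C)=O)C=C
F6 | step 12 | N-(1-methoxyalkyl)-2,6-lutidinium triflate of the triethylsilyl-protected aldehyde 21 | CCCCCCCCCCCCCC[C@H](OC(C)=O)[C@@](O[Si](CC)(CC)CC)(C(OC)[n+]1c(C)cccc1C)[C@H](OC(C)=O)C=C.[O-]S(=O)(=O)C(F)(F)F
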